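**Retrosynthetic overview**
1. Target 12 ⇒ (E)-selective Horner–Wadsworth–Emmons union of aldehyde 10 with coumarinylmethyl phosphonate 7; both coumarin rings are bought intact as 5,7-dimethoxycoumarin.
2. 10 ⇒ Claisen ring contraction of 2-styryl-3,4-dihydro-2H-pyran 9: the cyclohexene ring (formed last) and both carbon stereocentres come from one C2–O stereocentre.
3. 9 ⇒ Horner–Wadsworth–Emmons reaction of (R)-methacrolein dimer 2 with the same phosphonate 7.
4. 2 ⇒ key step: catalytic enantioselective oxa-Diels–Alder homodimerisation of methacrolein 1; the C–O bond closes the dihydropyran ring (formed first) and sets the only stereocentre a catalyst has to make.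
5. 7 ⇒ 5,7-dimethoxycoumarin 3 by C8 chloromethylation and Michaelis–Arbuzov reaction.

Assumption: the sense of induction of the new catalyst in step 1 cannot be known in advance; the aminoindanol antipode (both are commercial) that gives (R)-2 is used, written here as the (1R,2S) ligand. salin = dianion (C27H29NO2) of (1R,2S)-1-{[3-(adamantan-1-yl)-2-hydroxy-5-methylbenzylidene]amino}-2,3-dihydro-1H-inden-2-ol.

**Step 1**
Reactants: 1 methacrolein (two molecules)
Product: 2 (2R)-2,5-dimethyl-3,4-dihydro-2H-pyran-2-carbaldehyde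
Conditions: [CrCl(salin)] (5 mol%), powdered 4 Å MS, BHT (0.5 mol%), neat 1, 4 → 23 °C, 72 h; bulb-to-bulb distillation
Reagents that add atoms: none
Why: Proposed new method: an enantioselective oxa-Diels–Alder homodimerisation in which one trivalent chromium centre of the dimeric Lewis acid [CrCl(salin)] binds s-cis methacrolein through oxygen (LUMO-lowered 1-oxadiene) while the neighbouring chromium centre holds the formyl group of the second methacrolein, so that its C=C bond adds tail to tail (CH2–CH2 bond leading, then O–C closure on one enantiotopic face of the methyl- and formyl-bearing carbon) and the quaternary C2–O stereocentre is set as R by the chiral pocket; the closest known reactions are the uncatalysed thermal dimerisation of methacrolein to racemic 2 and the inverse-electron-demand hetero-Diels–Alder reaction of enals with enol ethers under tridentate Schiff-base chromium chloride catalysts.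

**Step 2**
Reactants: 3 5,7-dimethoxy-2H-chromen-2-one (5,7-dimethoxycoumarin)
Product: 5 8-(chloromethyl)-5,7-dimethoxy-2H-chromen-2-one, via hydroxymethyl coumarin 4 (not isolated)
Conditions: (CH2O)n, conc. aq. HCl, ZnCl2 (10 mol%), AcOH, 50 °C; recrystallisation
Reagents that add atoms: formaldehyde (as paraformaldehyde) C=O; hydrogen chloride Cl
Why: Blanc chloromethylation is an electrophilic aromatic substitution expected at C8, the open position ortho to 7-OMe and para to 5-OMe, and the benzylic alcohol 4 is converted to the chloride by HCl in the same pot; no stereocentre is formed.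

**Step 3**
Reactants: 5 8-(chloromethyl)-5,7-dimethoxy-2H-chromen-2-one
Product: 7 diethyl [(5,7-dimethoxy-2-oxo-2H-chromen-8-yl)methyl]phosphonate, via triethoxyphosphonium chloride 6 (not isolated)
Conditions: P(OEt)3 (neat, 5 equiv), 120 °C, EtCl distilled off
Reagents that add atoms: triethyl phosphite CCOP(OCC)OCC
Why: Michaelis–Arbuzov reaction: the electron-rich benzylic chloride alkylates phosphorus readily and chloride then dealkylates the alkoxyphosphonium salt 6 to the phosphonate.

**Step 4**
Reactants: 2 (2R)-2,5-dimethyl-3,4-dihydro-2H-pyran-2-carbaldehyde; 7 diethyl [(5,7-dimethoxy-2-oxo-2H-chromen-8-yl)methyl]phosphonate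
Product: 9 8-{(E)-2-[(2R)-2,5-dimethyl-3,4-dihydro-2H-pyran-2-yl]ethenyl}-5,7-dimethoxy-2H-chromen-2-one, via phosphonate carbanion potassium salt 8 (not isolated)
Conditions: KN(SiMe3)2 (1.05 equiv), THF, −78 → 0 °C; chromatography on Et3N-deactivated silica
Reagents that add atoms: none
Why: Horner–Wadsworth–Emmons olefination: the benzylic phosphonate carbanion adds to the non-enolisable aldehyde and reversible addition funnels to the (E)-alkene, while the quaternary C2 stereocentre (no α-hydrogen) is untouched.

**Step 5**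
Reactants: 9 8-{(E)-2-[(2R)-2,5-dimethyl-3,4-dihydro-2H-pyran-2-yl]ethenyl}-5,7-dimethoxy-2H-chromen-2-one
Product: 10 (1S,2S)-2-(5,7-dimethoxy-2-oxo-2H-chromen-8-yl)-1,4-dimethylcyclohex-3-ene-1-carbaldehyde
Conditions: degassed 1,2-dichlorobenzene, BHT (cat.), iPr2NEt (0.1 equiv), sealed tube, 200 °C
Reagents that add atoms: none
Why: Claisen rearrangement of a 2-alkenyl-3,4-dihydro-2H-pyran (Büchi ring contraction): the C3–C4 bridge forces a boat transition state in which the (E)-styryl terminus bonds to C5 on a single face, so the (R) C2–O stereocentre is relayed suprafacially into the (1S,2S) aldehyde with aryl and formyl cis, driven by C=O formation.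

**Step 6**
Reactants: 10 (1S,2S)-2-(5,7-dimethoxy-2-oxo-2H-chromen-8-yl)-1,4-dimethylcyclohex-3-ene-1-carbaldehyde; 7 diethyl [(5,7-dimethoxy-2-oxo-2H-chromen-8-yl)methyl]phosphonate
Product: 12 8-{(E)-2-[(1R,2R)-2-(5,7-dimethoxy-2-oxo-2H-chromen-8-yl)-1,4-dimethylcyclohex-3-en-1-yl]ethenyl}-5,7-dimethoxy-2H-chromen-2-one, via phosphonate carbanion sodium salt 11 (not isolated)
Conditions: NaN(SiMe3)2 (1.2 equiv), THF, −78 → 40 °C
Reagents that add atoms: none
Why: Horner–Wadsworth–Emmons olefination in which the tight sodium ion pair bridges the formyl and phosphoryl oxygens to help addition to the hindered neopentyl-type aldehyde and warming collapses the adduct to the (E)-styryl bond, while the quaternary formyl-bearing carbon means neither stereocentre can epimerise under the base (the descriptors change from S,S to R,R only through ligand priorities).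

**Compound list**
1 | methacrolein (2-methylprop-2-enal) | CC(=C)C=O | starting material
2 | (2R)-2,5-dimethyl-3,4-dihydro-2H-pyran-2-carbaldehyde | CC1=CO[C@](C)(CC1)C=O | intermediate
3 | 5,7-dimethoxy-2H-chromen-2-one | COc1cc(OC)c2ccc(=O)oc2c1 | starting material
4 | 8-(hydroxymethyl)-5,7-dimethoxy-2H-chromen-2-one | COc1cc(OC)c2ccc(=O)oc2c1CO | intermediate (not isolated)
5 | 8-(chloromethyl)-5,7-dimethoxy-2H-chromen-2-one | COc1cc(OC)c2ccc(=O)oc2c1CCl | intermediate
6 | triethoxy[(5,7-dimethoxy-2-oxo-2H-chromen-8-yl)methyl]phosphonium chloride | CCO[P+](OCC)(OCC)Cc1c(OC)cc(OC)c2ccc(=O)oc12.[Cl-] | intermediate (not isolated)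
7 | diethyl [(5,7-dimethoxy-2-oxo-2H-chromen-8-yl)methyl]phosphonate | CCOP(=O)(OCC)Cc1c(OC)cc(OC)c2ccc(=O)oc12 | intermediate
8 | potassium (diethoxyphosphoryl)(5,7-dimethoxy-2-oxo-2H-chromen-8-yl)methanide | CCOP(=O)(OCC)[CH-]c1c(OC)cc(OC)c2ccc(=O)oc12.[K+] | intermediate (not isolated)
9 | 8-{(E)-2-[(2R)-2,5-dimethyl-3,4-dihydro-2H-pyran-2-yl]ethenyl}-5,7-dimethoxy-2H-chromen-2-one | CC1=CO[C@](C)(CC1)/C=C/c1c(OC)cc(OC)c2ccc(=O)oc12 | intermediate
10 | (1S,2S)-2-(5,7-dimethoxy-2-oxo-2H-chromen-8-yl)-1,4-dimethylcyclohex-3-ene-1-carbaldehyde | O=C[C@@]1(C)CCC(C)=C[C@H]1c1c(OC)cc(OC)c2ccc(=O)oc12 | intermediate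
11 | sodium (diethoxyphosphoryl)(5,7-dimethoxy-2-oxo-2H-chromen-8-yl)methanide | CCOP(=O)(OCC)[CH-]c1c(OC)cc(OC)c2ccc(=O)oc12.[Na+] | intermediate (not isolated)
12 | 8-{(E)-2-[(1R,2R)-2-(5,7-dimethoxy-2-oxo-2H-chromen-8-yl)-1,4-dimethylcyclohex-3-en-1-yl]ethenyl}-5,7-dimethoxy-2H-chromen-2-one (CNP0164660.2) | COc1cc(OC)c2ccc(=O)oc2c1/C=C/[C@@]1(C)CCC(C)=C[C@H]1c1c(OC)cc(OC)c2ccc(=O)oc12 | target

**Totals**
Total step count: 6. Longest linear sequence: 5 steps (3 → 5 → 7 → 9 → 10 → 12); the methacrolein branch is 4 steps (1 → 2 → 9 → 10 → 12).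

**Three steps most likely to fail**

Step 1 (the proposed new method). The 2π partner is electron-poor, so the catalyst may not turn over or may give low ee. The fallback uses known chemistry, sets out from 1 and 7 and comes back at 9. Neat 1 is heated with hydroquinone at 150 °C in a sealed vessel (the known thermal dimerisation; the product is also a commercial bulk chemical) to give racemic 2,5-dimethyl-3,4-dihydro-2H-pyran-2-carbaldehyde F1. Olefination of F1 with carbanion 8 (from 7 and KN(SiMe3)2, THF) gives racemic 8-[(E)-2-(2,5-dimethyl-3,4-dihydro-2H-pyran-2-yl)ethenyl]-5,7-dimethoxy-2H-chromen-2-one F2. Preparative chiral SFC on an amylose carbamate phase separates F2 into 9 and the unwanted 8-{(E)-2-[(2S)-2,5-dimethyl-3,4-dihydro-2H-pyran-2-yl]ethenyl}-5,7-dimethoxy-2H-chromen-2-one F3. The same separation can polish the ee of 9 from step 1 if it is moderate.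

Step 5. The boat transition state builds a quaternary centre next to a bulky aryl-bearing carbon and needs about 200 °C, where ionisation of the tertiary allylic ether or retro-cycloaddition could erode yield and ee. The fallback replaces the rearrangement by a direct carbocyclic Diels–Alder reaction, sets out from 7 and 1 and comes back at 10. Carbanion 8 (from 7 and KN(SiMe3)2, THF, −78 °C) olefinates methacrolein 1 at the formyl group to give 5,7-dimethoxy-8-[(1E)-3-methylbuta-1,3-dien-1-yl]-2H-chromen-2-one F4. F4 then reacts with 1 under (S)-tetrahydro-1-(2-methylphenyl)-3,3-diphenyl-1H,3H-pyrrolo[1,2-c][1,3,2]oxazaborole (20 mol%) activated by HNTf2 in CH2Cl2 at −78 °C. The 1-aryl and 3-methyl groups of the diene both direct to the required regiochemistry, the endo mode places aryl and formyl cis, and the catalyst antipode is chosen to give 10.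

Step 6. The aldehyde is neopentyl-type and flanked by a bulky aryl group, carbanion 11 is only weakly stabilised, and the coumarin lactone is base-sensitive. The fallback swaps the olefination for methylenation plus Heck arylation, sets out from 10 and 3 and comes back at 12. Wittig methylenation of 10 (Ph3PCH3Br, KN(SiMe3)2, THF, 0 °C) gives 8-[(1R,6R)-6-ethenyl-3,6-dimethylcyclohex-2-en-1-yl]-5,7-dimethoxy-2H-chromen-2-one F5. Iodination of 3 (N-iodosuccinimide, CF3CO2H cat., MeCN) gives 8-iodo-5,7-dimethoxy-2H-chromen-2-one F6. Heck coupling of F5 with F6 (Pd(OAc)2, P(o-tol)3, K2CO3, DMF, 90 °C) gives 12; the quaternary carbon leaves only the benzylic hydrogen for β-hydride elimination, so only the (E)-styrene can form.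

**Further compounds**
F1 | step 1 | racemic 2,5-dimethyl-3,4-dihydro-2H-pyran-2-carbaldehyde | CC1=COC(C)(CC1)C=O
F2 | step 1 | racemic 8-[(E)-2-(2,5-dimethyl-3,4-dihydro-2H-pyran-2-yl)ethenyl]-5,7-dimethoxy-2H-chromen-2-one | CC1=COC(C)(CC1)/C=C/c1c(OC)cc(OC)c2ccc(=O)oc12
F3 | step 1 | 8-{(E)-2-[(2S)-2,5-dimethyl-3,4-dihydro-2H-pyran-2-yl]ethenyl}-5,7-dimethoxy-2H-chromen-2-one | CC1=CO[C@@](C)(CC1)/C=C/c1c(OC)cc(OC)c2ccc(=O)oc12
F4 | step 5 | 5,7-dimethoxy-8-[(1E)-3-methylbuta-1,3-dien-1-yl]-2H-chromen-2-one | CC(=C)/C=C/c1c(OC)cc(OC)c2ccc(=O)oc12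
F5 | step 6 | 8-[(1R,6R)-6-ethenyl-3,6-dimethylcyclohex-2-en-1-yl]-5,7-dimethoxy-2H-chromen-2-one | C=C[C@@]1(C)CCC(C)=C[C@H]1c1c(OC)cc(OC)c2ccc(=O)oc12
F6 | step 6 | 8-iodo-5,7-dimethoxy-2H-chromen-2-one | COc1cc(OC)c2ccc(=O)oc2c1I
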